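## Retrosynthetic overview

1. The strategy rests on the tropone ring. T7 (C=O), T1 (C–CO2Me), T2 (C–Me), T3 (C–H), T4 (carbon bearing the furan CH2), T5 (C–O of the furan) and T6 (C–Me) are the benzene ring of methyl 2,4-dihydroxy-3,6-dimethylbenzoate plus one CH (T3, from chloroform) placed between T2 and T4.
2. Key disconnection: tropone ⇒ spiro-fused 4-(dichloromethyl)cyclohexa-2,5-dienone (radical 3-exo closure of the CHCl radical onto T2, cleavage of T4–T2, loss of Cl) ⇒ spirocyclic phenol plus dichlorocarbene at the para (ring-fusion) carbon.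
3. Dihydrofuran ring ⇒ aryl C–O bond closed by palladium from a tertiary alcohol onto an aryl triflate (carbinol configuration kept) ⇒ C–C bond between an atraric-acid-derived benzyl bromide and a 2,2,3,6-substituted cyclohexanone (SmI2).
4. Cyclohexanone ⇒ (S)-carvone: C-6 methylation, C-6 allylation anti to isopropenyl, hydroboration of the allyl group, hydration of isopropenyl, face-selective hydrogenation of the enone. The propanoic acid is unmasked by Jones oxidation once the furan ring is closed.
5. Ring order: cyclohexane (carvone) and benzene (atraric acid) come with the starting materials; the dihydrofuran ring is closed third (step 11); the benzene ring is enlarged to the tropone last (step 14).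

Key step: step 14

Remarks on the chemistry:
- The side-chain acid is carried free through steps 13 and 14. Acid removal of a tert-butyl ester at the end would also ionise the tert-alkyl O–C bond of the tropone vinylogous ester, so no ester protecting group is used.
- The three-carbon acid chain enters as an allyl group. The cross-conjugated enolate of 6-methylcarvone and an acrylate would go on to a bicyclo[2.2.2]octanone by a second Michael addition.
- The furan ring is closed at the aryl carbon, not through a cation at the spiro carbon. A cation would lose the configuration set in step 10 and would be captured by the side-chain oxygen on the same face.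

## Route

Step 1
Reactants: 1 (S)-carvone
Product: 2 (5S)-2,6-dimethyl-5-(prop-1-en-2-yl)cyclohex-2-en-1-one (6-methylcarvone, both C-6 epimers)
Conditions: LiN(iPr)2, THF, −78 °C; MeI, −78 → 0 °C
Reagents that add atoms: iodomethane, CI
Why: Kinetic deprotonation at the only sp3 α-carbon (C-6) and SN2 methylation of the cross-conjugated lithium enolate (enolate alkylation); the C-6 configuration does not matter because this centre is enolised again in step 2.

Step 2
Reactants: 2 6-methylcarvone
Product: 3 (5R,6R)-2,6-dimethyl-6-(prop-2-en-1-yl)-5-(prop-1-en-2-yl)cyclohex-2-en-1-one (allyl trans, methyl cis to isopropenyl)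
Conditions: LiN(iPr)2, THF, −78 °C; allyl bromide, DMPU, −78 → 0 °C
Reagents that add atoms: allyl bromide, C=CCBr
Why: Second enolate alkylation at C-6, in which allyl bromide approaches the tetrasubstituted enolate on the face opposite the neighbouring isopropenyl group, so the quaternary centre is set with allyl trans and methyl cis to isopropenyl.

Step 3
Reactants: 3 allyl methyl carvone
Product: 4 (5R,6R)-6-(3-hydroxypropyl)-2,6-dimethyl-5-(prop-1-en-2-yl)cyclohex-2-en-1-one
Conditions: disiamylborane (from BH3·THF and 2-methylbut-2-ene), THF, 0 °C; NaBO3·4H2O, THF/H2O, rt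
Reagents that add atoms: sodium perborate, [Na+].[Na+].O[B-]1(O)OO[B-](O)(O)OO1
Why: Anti-Markovnikov hydroboration–oxidation in which the bulky dialkylborane should take the monosubstituted allyl alkene far faster than the 1,1-disubstituted isopropenyl alkene or the hindered conjugated ketone, and the perborate work-up is mild enough to leave the enone unepoxidised.

Step 4
Reactants: 4 primary alcohol
Product: 5 (5S,6R)-5-(2-hydroxypropan-2-yl)-6-(3-hydroxypropyl)-2,6-dimethylcyclohex-2-en-1-one
Conditions: Co(acac)2 (cat.), PhSiH3, O2 (1 atm), THF, rt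
Reagents that add atoms: dioxygen, O=O
Why: Mukaiyama hydration (hydrogen-atom transfer from a cobalt hydride to the 1,1-disubstituted alkene, capture of the tertiary radical by O2, reduction of the peroxide by the silane) should give the Markovnikov tertiary alcohol while the electron-poor trisubstituted enone reacts much more slowly; no stereocentre is formed.

Step 5
Reactants: 5 diol
Product: 7 (5S,6R)-6-{3-[(tert-butyldimethylsilyl)oxy]propyl}-2,6-dimethyl-5-{2-[(trimethylsilyl)oxy]propan-2-yl}cyclohex-2-en-1-one, via primary silyl ether 6 (not isolated)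
Conditions: TBSCl, imidazole, DMF, 0 °C; then TMSCl, rt
Reagents that add atoms: tert-butyldimethylsilyl chloride, CC(C)(C)[Si](C)(C)Cl; trimethylsilyl chloride, C[Si](C)(C)Cl
Why: Stepwise silyl ether formation in one flask, the primary hydroxyl taking the bulky silyl chloride first and the tertiary hydroxyl then taking the small trimethylsilyl group, so that neither hydroxyl interferes in steps 6, 10 and 11.

Step 6
Reactants: 7 bis-silyl enone
Product: 8 (2R,3S,6R)-2-{3-[(tert-butyldimethylsilyl)oxy]propyl}-2,6-dimethyl-3-{2-[(trimethylsilyl)oxy]propan-2-yl}cyclohexan-1-one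
Conditions: H2 (1 atm), Pd/C, EtOAc, rt
Reagents that add atoms: none
Why: Heterogeneous catalytic hydrogenation should add both hydrogens syn to the enone face that carries only the propyl chain, because the other face is screened by the C-6 methyl and the bulky 2-silyloxypropan-2-yl group, so the new methyl-bearing centre forms cis to both (the kinetic, less stable epimer, hence neutral conditions and no base afterwards).

Step 7
Reactants: 9 atraric acid (methyl 2,4-dihydroxy-3,6-dimethylbenzoate)
Product: 10 methyl 2-hydroxy-3,6-dimethyl-4-{[(trifluoromethyl)sulfonyl]oxy}benzoate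
Conditions: Tf2O (1.05 equiv), pyridine, CH2Cl2, −20 → 0 °C
Reagents that add atoms: trifluoromethanesulfonic anhydride, O=S(=O)(OS(=O)(=O)C(F)(F)F)C(F)(F)F
Why: Chemoselective O-sulfonylation (triflation) of the free 4-hydroxyl, the 2-hydroxyl being hydrogen-bonded to the ester carbonyl and flanked by two ortho substituents.

Step 8
Reactants: 10 aryl triflate
Product: 11 methyl 5-(bromomethyl)-2-hydroxy-3,6-dimethyl-4-{[(trifluoromethyl)sulfonyl]oxy}benzoate
Conditions: (CH2O)n, HBr, AcOH, 50 °C
Reagents that add atoms: formaldehyde (as paraformaldehyde), C=O; hydrogen bromide, Br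
Why: Bromomethylation (Blanc-type electrophilic aromatic substitution with protonated formaldehyde, then bromide for hydroxyl) at C-5, the only free ring position, which is para to the hydroxyl and ortho to a methyl group.

Step 9
Reactants: 11 bromomethyl phenol
Product: 12 methyl 5-(bromomethyl)-3,6-dimethyl-4-{[(trifluoromethyl)sulfonyl]oxy}-2-[(triisopropylsilyl)oxy]benzoate
Conditions: TIPSOTf, 2,6-lutidine, CH2Cl2, 0 °C → rt
Reagents that add atoms: triisopropylsilyl trifluoromethanesulfonate, CC(C)[Si](OS(=O)(=O)C(F)(F)F)(C(C)C)C(C)C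
Why: Silylation of the phenol with a silyl triflate and a hindered pyridine base that does not displace the benzylic bromide, masking the acidic hydroxyl for the organometallic step.

Step 10
Reactants: 8 cyclohexanone; 12 benzyl bromide
Product: 13 methyl 5-{[(1R,2R,3S,6R)-2-{3-[(tert-butyldimethylsilyl)oxy]propyl}-1-hydroxy-2,6-dimethyl-3-{2-[(trimethylsilyl)oxy]propan-2-yl}cyclohexyl]methyl}-3,6-dimethyl-4-{[(trifluoromethyl)sulfonyl]oxy}-2-[(triisopropylsilyl)oxy]benzoate
Conditions: SmI2 (THF), 12 added slowly to 8 and SmI2, 0 °C → rt; aq NH4Cl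
Reagents that add atoms: none
Why: Samarium Barbier reaction (two single-electron transfers turn the benzylic bromide into a benzylsamarium species that adds to the ketone), with attack from the carbonyl face opposite the two α-methyl groups and the β-silyloxyalkyl group, which puts the benzyl group cis to the propyl chain and the hydroxyl cis to both methyls; the aryl triflate and the hindered ester are not reduced by SmI2 in THF.

Step 11
Reactants: 13 tertiary alcohol
Product: 14 methyl (2R,2'R,3'S,6'R)-2'-{3-[(tert-butyldimethylsilyl)oxy]propyl}-2',4,6',7-tetramethyl-6-[(triisopropylsilyl)oxy]-3'-{2-[(trimethylsilyl)oxy]propan-2-yl}-3H-spiro[1-benzofuran-2,1'-cyclohexane]-5-carboxylate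
Conditions: Pd(OAc)2 (cat.), 2-(di-tert-butylphosphino)-1,1'-binaphthyl, Cs2CO3, toluene, 90 °C
Reagents that add atoms: none
Why: Buchwald-type palladium-catalysed intramolecular aryl etherification (oxidative addition into the aryl triflate, alkoxide binding, C–O reductive elimination eased by the para ester) closes the five-membered ring at the aryl carbon, so the configuration of the carbinol carbon from step 10 is kept and no cation forms at the spiro centre.

Step 12
Reactants: 14 spiro ether
Product: 15 3-[(2R,2'R,3'S,6'R)-3'-(2-hydroxypropan-2-yl)-5-(methoxycarbonyl)-2',4,6',7-tetramethyl-6-[(triisopropylsilyl)oxy]-3H-spiro[1-benzofuran-2,1'-cyclohexan]-2'-yl]propanoic acid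
Conditions: CrO3, H2SO4, acetone/H2O, 0 °C
Reagents that add atoms: water, O
Why: Jones oxidation, in which the aqueous acid removes the primary tert-butyldimethylsilyl and the tertiary trimethylsilyl ethers and chromic acid oxidises the freed primary alcohol via the aldehyde hydrate to the carboxylic acid, while the aryl silyl ether, the tertiary alcohol and the aryl ether should not be attacked at 0 °C.

Step 13
Reactants: 15 silyl-protected phenol acid
Product: 17 3-[(2R,2'R,3'S,6'R)-3a-(dichloromethyl)-3'-(2-hydroxypropan-2-yl)-5-(methoxycarbonyl)-2',4,6',7-tetramethyl-6-oxo-3a,6-dihydro-3H-spiro[1-benzofuran-2,1'-cyclohexan]-2'-yl]propanoic acid (both C-3a epimers), via free phenol 16 (not isolated)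
Conditions: NaOH, H2O/MeOH, 65 °C; then CHCl3 (slow addition), 65 °C; NaH2PO4 to pH 5, 0 °C
Reagents that add atoms: chloroform, ClC(Cl)Cl
Why: Hydroxide first cleaves the aryl silyl ether, and the phenoxide then undergoes the abnormal Reimer–Tiemann reaction, dichlorocarbene being attacked by the para carbon (ring-fusion carbon C-3a), which carries no hydrogen, so the 4-(dichloromethyl)cyclohexa-2,5-dienone cannot rearomatise; the new quaternary centre forms as a mixture that converges in step 14, and the doubly ortho-substituted methyl ester resists hydroxide.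

Step 14
Reactants: 17 spiro 3a-(dichloromethyl)dienone acid
Product: 18 3-[(2R,2'R,3'S,6'R)-3'-(2-hydroxypropan-2-yl)-6-(methoxycarbonyl)-2',5,6',8-tetramethyl-7-oxo-3H,7H-spiro[cyclohepta[b]furan-2,1'-cyclohexan]-2'-yl]propanoic acid (target, CNP0448476.2)
Conditions: Bu3SnH (2.5 equiv, slow addition), AIBN (cat.), benzene (0.01 M), 80 °C
Reagents that add atoms: none
Why: Bu3Sn• abstracts one chlorine, and the α-chloroalkyl radical on the exocyclic carbon (the future T3) closes 3-exo-trig onto T2 of the ester-bearing enone, giving a cyclopropylcarbinyl radical at T1 that is stabilised by both the ketone and the ester. β-Scission of the old T4–T2 bond (T3–T2 is kept) opens the cyclopropane into the seven-membered ring, and the T4 radical, allylic to the T5=T6–T7=O unit, expels the remaining chlorine atom from T3 to give the tropone, the chlorine being taken up by the second equivalent of tin hydride. The closest known reaction is the tin-hydride ring enlargement of 4-(dichloromethyl)cyclohexa-2,5-dienones from abnormal Reimer–Tiemann reactions to tropones. The three-membered ring closes transiently by 3-exo-trig radical addition, and the seven-membered ring arises by fragmentation of that cyclopropane (six to seven), not by a direct seven-ring cyclisation. No stereocentre is created and the C-3a centre of 17 is destroyed, so both epimers converge. The step needs attack at T2 and not at the alkoxy-bearing T5, and ring opening with chlorine loss must outrun hydrogen transfer: the nucleophilic radical prefers the electron-poor T1=T2 alkene and the malonyl-type radical, and slow addition of Bu3SnH at high dilution keeps the hydride concentration low.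

## Compound list

1 | (S)-carvone, (5S)-2-methyl-5-(prop-1-en-2-yl)cyclohex-2-en-1-one | CC1=CC[C@@H](CC1=O)C(C)=C | starting material
2 | (5S)-2,6-dimethyl-5-(prop-1-en-2-yl)cyclohex-2-en-1-one (both C-6 epimers) | CC1=CC[C@@H](C(C)C1=O)C(C)=C | intermediate
3 | (5R,6R)-2,6-dimethyl-6-(prop-2-en-1-yl)-5-(prop-1-en-2-yl)cyclohex-2-en-1-one | O=C1C(C)=CC[C@H](C(C)=C)[C@@]1(C)CC=C | intermediate
4 | (5R,6R)-6-(3-hydroxypropyl)-2,6-dimethyl-5-(prop-1-en-2-yl)cyclohex-2-en-1-one | O=C1C(C)=CC[C@H](C(C)=C)[C@@]1(C)CCCO | intermediate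
5 | (5S,6R)-5-(2-hydroxypropan-2-yl)-6-(3-hydroxypropyl)-2,6-dimethylcyclohex-2-en-1-one | O=C1C(C)=CC[C@H](C(C)(C)O)[C@@]1(C)CCCO | intermediate
6 | (5S,6R)-6-{3-[(tert-butyldimethylsilyl)oxy]propyl}-5-(2-hydroxypropan-2-yl)-2,6-dimethylcyclohex-2-en-1-one | O=C1C(C)=CC[C@H](C(C)(C)O)[C@@]1(C)CCCO[Si](C)(C)C(C)(C)C | intermediate (not isolated)
7 | (5S,6R)-6-{3-[(tert-butyldimethylsilyl)oxy]propyl}-2,6-dimethyl-5-{2-[(trimethylsilyl)oxy]propan-2-yl}cyclohex-2-en-1-one | O=C1C(C)=CC[C@H](C(C)(C)O[Si](C)(C)C)[C@@]1(C)CCCO[Si](C)(C)C(C)(C)C | intermediate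
8 | (2R,3S,6R)-2-{3-[(tert-butyldimethylsilyl)oxy]propyl}-2,6-dimethyl-3-{2-[(trimethylsilyl)oxy]propan-2-yl}cyclohexan-1-one | O=C1[C@H](C)CC[C@H](C(C)(C)O[Si](C)(C)C)[C@@]1(C)CCCO[Si](C)(C)C(C)(C)C | intermediate
9 | atraric acid, methyl 2,4-dihydroxy-3,6-dimethylbenzoate | COC(=O)c1c(C)cc(O)c(C)c1O | starting material
10 | methyl 2-hydroxy-3,6-dimethyl-4-{[(trifluoromethyl)sulfonyl]oxy}benzoate | COC(=O)c1c(C)cc(OS(=O)(=O)C(F)(F)F)c(C)c1O | intermediate
11 | methyl 5-(bromomethyl)-2-hydroxy-3,6-dimethyl-4-{[(trifluoromethyl)sulfonyl]oxy}benzoate | COC(=O)c1c(C)c(CBr)c(OS(=O)(=O)C(F)(F)F)c(C)c1O | intermediate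
12 | methyl 5-(bromomethyl)-3,6-dimethyl-4-{[(trifluoromethyl)sulfonyl]oxy}-2-[(triisopropylsilyl)oxy]benzoate | COC(=O)c1c(C)c(CBr)c(OS(=O)(=O)C(F)(F)F)c(C)c1O[Si](C(C)C)(C(C)C)C(C)C | intermediate
13 | methyl 5-{[(1R,2R,3S,6R)-2-{3-[(tert-butyldimethylsilyl)oxy]propyl}-1-hydroxy-2,6-dimethyl-3-{2-[(trimethylsilyl)oxy]propan-2-yl}cyclohexyl]methyl}-3,6-dimethyl-4-{[(trifluoromethyl)sulfonyl]oxy}-2-[(triisopropylsilyl)oxy]benzoate | O[C@]1(Cc2c(C)c(C(=O)OC)c(O[Si](C(C)C)(C(C)C)C(C)C)c(C)c2OS(=O)(=O)C(F)(F)F)[C@H](C)CC[C@H](C(C)(C)O[Si](C)(C)C)[C@@]1(C)CCCO[Si](C)(C)C(C)(C)C | intermediate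
14 | methyl (2R,2'R,3'S,6'R)-2'-{3-[(tert-butyldimethylsilyl)oxy]propyl}-2',4,6',7-tetramethyl-6-[(triisopropylsilyl)oxy]-3'-{2-[(trimethylsilyl)oxy]propan-2-yl}-3H-spiro[1-benzofuran-2,1'-cyclohexane]-5-carboxylate | COC(=O)c1c(C)c2c(c(C)c1O[Si](C(C)C)(C(C)C)C(C)C)O[C@]1(C2)[C@H](C)CC[C@H](C(C)(C)O[Si](C)(C)C)[C@@]1(C)CCCO[Si](C)(C)C(C)(C)C | intermediate
15 | 3-[(2R,2'R,3'S,6'R)-3'-(2-hydroxypropan-2-yl)-5-(methoxycarbonyl)-2',4,6',7-tetramethyl-6-[(triisopropylsilyl)oxy]-3H-spiro[1-benzofuran-2,1'-cyclohexan]-2'-yl]propanoic acid | COC(=O)c1c(C)c2c(c(C)c1O[Si](C(C)C)(C(C)C)C(C)C)O[C@]1(C2)[C@H](C)CC[C@H](C(C)(C)O)[C@@]1(C)CCC(=O)O | intermediate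
16 | 3-[(2R,2'R,3'S,6'R)-6-hydroxy-3'-(2-hydroxypropan-2-yl)-5-(methoxycarbonyl)-2',4,6',7-tetramethyl-3H-spiro[1-benzofuran-2,1'-cyclohexan]-2'-yl]propanoic acid | COC(=O)c1c(C)c2c(c(C)c1O)O[C@]1(C2)[C@H](C)CC[C@H](C(C)(C)O)[C@@]1(C)CCC(=O)O | intermediate (not isolated)
17 | 3-[(2R,2'R,3'S,6'R)-3a-(dichloromethyl)-3'-(2-hydroxypropan-2-yl)-5-(methoxycarbonyl)-2',4,6',7-tetramethyl-6-oxo-3a,6-dihydro-3H-spiro[1-benzofuran-2,1'-cyclohexan]-2'-yl]propanoic acid (both C-3a epimers) | COC(=O)C1=C(C)C2(C(Cl)Cl)C(=C(C)C1=O)O[C@]1(C2)[C@H](C)CC[C@H](C(C)(C)O)[C@@]1(C)CCC(=O)O | intermediate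
18 | 3-[(2R,2'R,3'S,6'R)-3'-(2-hydroxypropan-2-yl)-6-(methoxycarbonyl)-2',5,6',8-tetramethyl-7-oxo-3H,7H-spiro[cyclohepta[b]furan-2,1'-cyclohexan]-2'-yl]propanoic acid | COC(=O)c1c(C)cc2c(c(C)c1=O)O[C@]1(C2)[C@H](C)CC[C@H](C(C)(C)O)[C@@]1(C)CCC(=O)O | target

## Step count and risks

Total step count: 14. Longest linear sequence: 11 steps (steps 1–6 and 10–14, from (S)-carvone); the arene branch (steps 7–9) joins at step 10.

The three steps most likely to fail:

1. Step 13 (dearomatisation). The carbene may be captured at the methyl-bearing ortho carbon between the two oxygens instead of the more crowded ring-fusion carbon, or be hydrolysed before it meets the phenoxide, so that conversion to the para dienone stays low. The fallback sets out from 15 and comes back at 18. Bu4NF in THF would give the isolated phenol 16. Its potassium salts (KOtBu, 18-crown-6, THF, −20 °C) would be treated with CHBr3 and more KOtBu. Dibromocarbene is then made by alkoxide with no water or hydroxide competing for it, and it meets a crown-ether-separated phenoxide that lacks cation-guided ortho delivery. This should give the 3a-(dibromomethyl) dienone acid F1. Its weaker carbon–halogen bonds would allow the same radical ring enlargement with Bu3SnH and Et3B/air at room temperature, delivering 18.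

2. Step 10 (samarium union). Reductive dimerisation of the benzyl bromide, or protonation of the benzylsamarium species, may outrun addition to the very hindered carbonyl. The fallback sets out from 12 and 8 and comes back at 13. Activated magnesium (from MgCl2 and lithium naphthalenide) in THF at −78 °C would convert 12 into the benzylmagnesium bromide F2. Anhydrous CeCl3 at −78 °C would turn it into the benzylcerium dichloride F3, a weakly basic and strongly carbonyl-seeking two-electron nucleophile. F3 would add to 8 at −78 °C from the same face to give 13.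

3. Step 11 (palladium etherification). The hindered tertiary alkoxide may bind to arylpalladium too slowly, so that protodetriflation or β-carbon elimination of the alkoxide takes over. The fallback sets out from 13 and comes back at 14. Ruthenium-catalysed triflate–halide exchange ([Cp*Ru(MeCN)3]OTf, NaI, 1,3-dimethyl-2-imidazolidinone, 100 °C) would give the aryl iodide F4. A copper-mediated intramolecular Ullmann etherification (CuI, 3,4,7,8-tetramethyl-1,10-phenanthroline, Cs2CO3, toluene, 110 °C) would then close the furan ring at the aryl carbon, again with retention at the carbinol centre, to give 14.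

## Further compounds

F1 | step 13 | 3-[(2R,2'R,3'S,6'R)-3a-(dibromomethyl)-3'-(2-hydroxypropan-2-yl)-5-(methoxycarbonyl)-2',4,6',7-tetramethyl-6-oxo-3a,6-dihydro-3H-spiro[1-benzofuran-2,1'-cyclohexan]-2'-yl]propanoic acid (both C-3a epimers) | COC(=O)C1=C(C)C2(C(Br)Br)C(=C(C)C1=O)O[C@]1(C2)[C@H](C)CC[C@H](C(C)(C)O)[C@@]1(C)CCC(=O)O
F2 | step 10 | {[3-(methoxycarbonyl)-2,5-dimethyl-6-{[(trifluoromethyl)sulfonyl]oxy}-4-[(triisopropylsilyl)oxy]phenyl]methyl}magnesium bromide | COC(=O)c1c(C)c(C[Mg]Br)c(OS(=O)(=O)C(F)(F)F)c(C)c1O[Si](C(C)C)(C(C)C)C(C)C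
F3 | step 10 | {[3-(methoxycarbonyl)-2,5-dimethyl-6-{[(trifluoromethyl)sulfonyl]oxy}-4-[(triisopropylsilyl)oxy]phenyl]methyl}cerium dichloride | COC(=O)c1c(C)c(C[Ce](Cl)Cl)c(OS(=O)(=O)C(F)(F)F)c(C)c1O[Si](C(C)C)(C(C)C)C(C)C
F4 | step 11 | methyl 5-{[(1R,2R,3S,6R)-2-{3-[(tert-butyldimethylsilyl)oxy]propyl}-1-hydroxy-2,6-dimethyl-3-{2-[(trimethylsilyl)oxy]propan-2-yl}cyclohexyl]methyl}-4-iodo-3,6-dimethyl-2-[(triisopropylsilyl)oxy]benzoate | O[C@]1(Cc2c(C)c(C(=O)OC)c(O[Si](C(C)C)(C(C)C)C(C)C)c(C)c2I)[C@H](C)CC[C@H](C(C)(C)O[Si](C)(C)C)[C@@]1(C)CCCO[Si](C)(C)C(C)(C)C
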